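**Assumption:** the target SMILES encodes (1S,2S), the threo (syn in zigzag) β-O-4 arrangement. The aryloxyacetyl imide is assumed to behave as an Evans glycolate, giving a Z-boron enolate and the Evans-syn aldol.

**Retrosynthesis**
- The target is 4-[(1S,2S)-1,3-dihydroxy-1-(4-hydroxy-3-methoxyphenyl)propan-2-yl]oxy-3,5-dimethoxybenzoic acid.
- Remove the Bn groups and the methyl ester, then reduce the imide to the γ-CH2OH. This gives a syn aldol adduct of an aryloxyacetyl oxazolidinone with O-benzylvanillin, which sets Cα and Cβ together.
- The aryloxyacetyl imide comes from N-chloroacetyl-(R)-4-benzyloxazolidinone plus methyl syringate.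
- No rings are built; both arenes are purchased, and the oxazolidinone is a recovered auxiliary.
- Numbered compounds are substrates, products and atom-contributing reagents. Bases, catalysts and solvents are not numbered.

**Step 1**
Reactants: 1 (R)-4-benzyloxazolidin-2-one; 2 chloroacetyl chloride
Product: 3 (R)-4-benzyl-3-(chloroacetyl)oxazolidin-2-one
Conditions: n-BuLi, THF, −78 °C; then 2, −78 °C → 0 °C
Reagents that add atoms: chloroacetyl chloride, ClCC(=O)Cl
Why: N-lithiation followed by N-acylation (Schotten–Baumann-type) installs the chiral auxiliary, whose stereocentre is untouched.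

**Step 2**
Reactants: 3; 4 methyl syringate (methyl 4-hydroxy-3,5-dimethoxybenzoate)
Product: 5 (R)-4-benzyl-3-[2-(2,6-dimethoxy-4-methoxycarbonylphenoxy)acetyl]oxazolidin-2-one
Conditions: K2CO3, NaI (cat.), DMF, 50 °C
Reagents that add atoms: none (the aryloxide replaces Cl)
Why: Williamson ether synthesis (SN2) of the phenoxide on the activated α-chloro imide, with Finkelstein activation by iodide. This forms the β-aryl ether C–O bond, and no stereocentre is formed.

**Step 3**
Reactants: 5; 6 4-benzyloxy-3-methoxybenzaldehyde
Product: 7 (R)-4-benzyl-3-[(2R,3S)-3-(4-benzyloxy-3-methoxyphenyl)-3-hydroxy-2-(2,6-dimethoxy-4-methoxycarbonylphenoxy)propanoyl]oxazolidin-2-one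
Conditions: Bu2BOTf, iPr2NEt, CH2Cl2, −78 → 0 °C; add 6 at −78 °C; then pH 7 buffer, MeOH, 30% H2O2, 0 °C
Reagents that add atoms: none
Why: Evans syn aldol. The Z-boron enolate reacts through a Zimmerman–Traxler chair with dipole-minimised orientation of the (R)-benzyl auxiliary. This sets both new centres in one step, syn, with the (2R,3S) sense (Cβ R, Cα S in this numbering). After the imide is reduced to CH2OH, Cβ becomes S by CIP priority change only, so the diol is (αS,βS), i.e. threo.

**Step 4**
Reactants: 7
Product: 8 methyl 4-{[(1S,2S)-1-(4-benzyloxy-3-methoxyphenyl)-1,3-dihydroxypropan-2-yl]oxy}-3,5-dimethoxybenzoate (auxiliary 1 is recovered)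
Conditions: NaBH4, THF/H2O (3:1), 0 °C → rt
Reagents that add atoms: none (only H is added)
Why: Reductive cleavage of the N-acyl oxazolidinone to the primary alcohol. The aryl methyl ester and benzyl ethers are inert under these conditions, and no stereocentre is touched.

**Step 5**
Reactants: 8; 9 lithium hydroxide
Product: 10 4-{[(1S,2S)-1-(4-benzyloxy-3-methoxyphenyl)-1,3-dihydroxypropan-2-yl]oxy}-3,5-dimethoxybenzoic acid
Conditions: LiOH·H2O, THF/MeOH/H2O, rt; then KHSO4 to pH ~3
Reagents that add atoms: lithium hydroxide, [Li+].[OH-]
Why: Saponification of the methyl benzoate. The free diol, benzyl ether and both stereocentres are unaffected, and the mild acidification avoids quinone-methide formation.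

**Step 6**
Reactants: 10
Product: 11 target, 4-{[(1S,2S)-1,3-dihydroxy-1-(4-hydroxy-3-methoxyphenyl)propan-2-yl]oxy}-3,5-dimethoxybenzoic acid
Conditions: H2 (1 atm), 10% Pd/C, EtOAc/EtOH, rt, 1–2 h
Reagents that add atoms: none (only H is added)
Why: Catalytic hydrogenolysis of the phenolic benzyl ether (toluene is lost). It is run neutral and short to preserve the benzylic alcohol, and the stereocentres are unchanged.

**Compound list**

| No. | Name | SMILES | Role |
|---|---|---|---|
| 1 | (R)-4-benzyloxazolidin-2-one | O=C1N[C@H](Cc2ccccc2)CO1 | starting material |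
| 2 | chloroacetyl chloride | ClCC(=O)Cl | starting material |
| 3 | (R)-4-benzyl-3-(chloroacetyl)oxazolidin-2-one | ClCC(=O)N1[C@H](Cc2ccccc2)COC1=O | intermediate |
| 4 | methyl syringate | COC(=O)c1cc(OC)c(O)c(OC)c1 | starting material |
| 5 | aryloxyacetyl imide | COC(=O)c1cc(OC)c(OCC(=O)N2[C@H](Cc3ccccc3)COC2=O)c(OC)c1 | intermediate |
| 6 | 4-benzyloxy-3-methoxybenzaldehyde | COc1cc(C=O)ccc1OCc1ccccc1 | starting material |
| 7 | syn aldol adduct (2R,3S) | COC(=O)c1cc(OC)c(O[C@@H](C(=O)N2[C@H](Cc3ccccc3)COC2=O)[C@@H](O)c2ccc(OCc3ccccc3)c(OC)c2)c(OC)c1 | intermediate |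
| 8 | diol methyl ester (1S,2S) | COc1cc([C@H](O)[C@H](CO)Oc2c(OC)cc(C(=O)OC)cc2OC)ccc1OCc1ccccc1 | intermediate |
| 9 | lithium hydroxide | [Li+].[OH-] | reagent |
| 10 | O-benzyl acid (1S,2S) | COc1cc([C@H](O)[C@H](CO)Oc2c(OC)cc(C(=O)O)cc2OC)ccc1OCc1ccccc1 | intermediate |
| 11 | target | COc1cc([C@H](O)[C@H](CO)Oc2c(OC)cc(C(=O)O)cc2OC)ccc1O | target |

**Total steps:** 6. **Longest linear sequence:** 6.

**Three steps most likely to fail**
1. **Step 3 (aldol).** Aryloxy enolates may enolise poorly or give reduced syn selectivity, and the adduct can retro-aldolise.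
   - Fallback: change the stereocontrol strategy. Acylate methyl syringate-derived aryloxyacetate with the O-benzylvanillic acid derivative to make the α-aryloxy β-ketoester. Then do a Ru-TsDPEN asymmetric transfer hydrogenation with dynamic kinetic resolution, and reduce the ester to CH2OH.
2. **Step 4 (NaBH4 cleavage).** The acidic α-aryloxy imide can epimerise at Cβ, or the methyl ester can be over-reduced.
   - Fallback: remove the auxiliary by transesterification instead (Mg(OMe)2/MeOH, or MeOMgBr) to the β-hydroxy methyl ester. Then reduce selectively with LiBH4 at −20 °C, or use the thiazolidinethione auxiliary with a different reductive removal.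
3. **Step 6 (hydrogenolysis).** Pd/C can over-reduce the electron-rich benzylic alcohol.
   - Fallback: use the 4-allyloxy-3-methoxybenzaldehyde analogue in step 3 and remove the allyl group with Pd(PPh3)4/morpholine after saponification, which avoids hydrogenolysis entirely.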